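Decide the temperature of these flasks by counting how many lifetimes of the starting material fit into the time they get.

| flask | starting material | partner | second reagent | third reagent | temperature | remark | time |
|---|---|---|---|---|---|---|---|
| gamma | 16 mM | 19.2 mM | 19.2 mM | 27 mM | 40 °C | run made earlier |  |
| theta | 16 mM | 19.2 mM | 19.2 mM | 42 mM | 60 °C | run made earlier |  |
| spring | 16 mM | 19.2 mM | 19.2 mM | 19.2 mM | 45 °C |  | 15 min |
| summer | 16 mM | 19.2 mM | 19.2 mM | 19.2 mM | 75 °C |  | 15 min |
| midnight | 16 mM | 19.2 mM | 19.2 mM | 19.2 mM | 60 °C |  | 15 min |

- gamma (time / min: target / %, starting material / %): 1.00: 0.1, 93.4; 3.00: 0, 85.1; 6.00: 0.1, 77.4; 10.0: 1.1, 69.8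
- theta (time / min: target / %, starting material / %): 0.500: 0, 88.4; 1.33: 0.2, 76.9; 3.00: 2.3, 62.3; 5.00: 5.5, 51.7

(each reading ± 0.3 percentage points)

- a species is counted by the starting material in it: one self-condensation product counts as two
- the earlier runs were read with a standard deviation of 0.3 percentage points
- on the list of suspects stand: starting material + partner -> intermediate A; second reagent + intermediate A -> intermediate B; third reagent + intermediate B -> target; starting material + second reagent -> side product; 2 starting material -> self-condensation product; 2 partner -> homo dimer

- the best flask by amount of target, in percent of the starting material charged; "all alike" if 1.5 percentage points covers them all (spring / summer / midnight / all alike)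
- amount of target at the end, in percent of the starting material charged, spring
- amount of target at the end, in percent of the starting material charged, summer
- amount of target at the end, in percent of the starting material charged, midnight

Turn the third reagent first. Spring, summer and midnight each hold 19.2 mM, less than either run, but on the list it enters at the last step, on intermediate B. By hand, then, it stretches the lag in target and leaves the loss of starting material alone, and being equal in these flasks it doesn't rank them. The time is 15 min in each, so it doesn't rank them either.

The flasks differ in temperature: 45 °C, 60 °C and 75 °C. Read the loss of starting material as pseudo-first-order, with a lifetime equal to the time over the logarithm of charge over remainder. The last theta reading gives 7.58 min at 60 °C. The last gamma reading gives 27.8 min at 40 °C, longer, and the pair, taking the third reagent to leave that loss alone, gives an activation energy of 56.4 kJ mol⁻¹.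

For summer 4.76 lifetimes fit, and this lifetime count, the flask's time over the lifetime at its temperature, is what I carry. Midnight has 1.98 and spring 0.758. As fractions of the charge these counts leave 0.857%, 13.8% and 46.9%. The first theta reading gives a lifetime of 4.06 min, shorter than the later one, so in theta the loss slows and I expect more to remain than these fractions say.

Target is made from starting material that has gone. I therefore put summer first, but ahead of midnight by a factor of just 1.15.

The forecast names summer and gives 4%, 30% and 16% for spring, summer and midnight, saying “it is still expected to be best”, and its summer-to-midnight ratio of 1.88 is higher than mine.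

The flasks give 4.13% in spring, 11.3% in midnight and 15.3% in summer, so summer is best, by a ratio to midnight of 1.35.

    starting material + partner → intermediate A (k = 0.210 M⁻¹ s⁻¹, Ea = 56.0 kJ mol⁻¹)
    second reagent + intermediate A → intermediate B (k = 0.192 M⁻¹ s⁻¹, Ea = 62.0 kJ mol⁻¹)
    third reagent + intermediate B → target (k = 0.293 M⁻¹ s⁻¹, Ea = 58.0 kJ mol⁻¹)
    starting material + second reagent → side product (k = 0.104 M⁻¹ s⁻¹, Ea = 70.0 kJ mol⁻¹)
    2 starting material → self-condensation product (k = 1.19 × 10⁻⁴ M⁻¹ s⁻¹, Ea = 71.0 kJ mol⁻¹)
    2 partner → homo dimer (k = 1.52 M⁻¹ s⁻¹, Ea = 54.0 kJ mol⁻¹)
    (constants at 60 °C)

Summer's count of 4.76 left 0.857% of the starting material on paper, and the flask holds 8.50%, more. The neighbouring flask repeats summer at 50 °C, where the same reckoning gives a count of 1.05 and a remainder of 35.0%. That flask holds 44% of its starting material, again more than the count leaves, and it gives 6.45% of target.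

Readings and results are calculated for an exercise; noise was put on by code.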